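The route rests on opening the pyran ring (ring C) of the middle flavan unit at C3–C4 and O1–C2. C4 of that unit carries two aryl groups, its own ring A (via C4a) and ring A of the lower unit (via C8), and sits next to the O1-bearing carbon C8a: the pattern of the methide carbon of an o-quinone methide. C3 carries oxygen and maps onto the α-carbon of a protected glycolaldehyde. One amine-catalysed conjugate addition/hemiacetalisation thus forms both bonds, closes ring C and sets C3 and C4 (3,4-trans). The precursor is a diaryl carbinol joining a free-phenol phloroglucinol ring to C8 of the protected lower epicatechin.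

Key step: step 8

Remark: flavan numbering is used and the units are called top, middle and lower (target = epicatechin-(4β→8)-epicatechin 3-O-gallate-(4β→8)-epicatechin 3-O-gallate); Bn = benzyl, TBS = tert-butyldimethylsilyl. Compounds 15 and 20 are taken as purchasable. The phenol that becomes O1 is masked as an allyl ether, because a silyl group there would be expected to shift onto the new benzylic alkoxide during the aryllithium addition. The middle C2 aryl group is brought in by Grignard opening of the lactol and Mitsunobu closure.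

Step 1
Reactants: 1 (−)-epicatechin
Product: 2 5,7,3',4'-tetra-O-benzylepicatechin (2R,3R; 3-OH free)
Conditions: BnBr (4.4 equiv), K2CO3, DMF, 0 °C → rt
Reagents that add atoms: benzyl bromide, BrCc1ccccc1
Why: Williamson etherification, in which K2CO3 ionises only the four phenols so that benzyl bromide leaves the secondary 3-OH free and no stereocentre is touched.

Step 2
Reactants: 2 5,7,3',4'-tetra-O-benzylepicatechin
Product: 3 5,7,3',4'-tetra-O-benzyl-3-O-TBS-epicatechin
Conditions: TBSCl, imidazole, DMF, rt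
Reagents that add atoms: tert-butyldimethylsilyl chloride, CC(C)(C)[Si](C)(C)Cl
Why: Imidazole-promoted silylation of the single remaining hydroxyl gives a silyl ether that tolerates organolithium and Grignard reagents and is later removed together with its twin by fluoride.

Step 3
Reactants: 3 5,7,3',4'-tetra-O-benzyl-3-O-TBS-epicatechin
Product: 4 8-bromo-5,7,3',4'-tetra-O-benzyl-3-O-TBS-epicatechin
Conditions: NBS (1.0 equiv), CH2Cl2, −78 °C → rt
Reagents that add atoms: N-bromosuccinimide, O=C1CCC(=O)N1Br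
Why: Electrophilic aromatic bromination of the phloroglucinol-type ring A with one equivalent of NBS should go to C8, the more reactive of the two free positions in 5,7-di-O-benzyl flavans, with C6 left untouched.

Step 4
Reactants: 5 2,4,6-trihydroxybenzaldehyde
Product: 6 2,4-bis(benzyloxy)-6-hydroxybenzaldehyde
Conditions: BnBr (2.1 equiv), K2CO3, DMF, rt
Reagents that add atoms: benzyl bromide, BrCc1ccccc1
Why: Williamson etherification that stops at the dibenzyl ether because the last hydroxyl, ortho to the formyl group, is locked in an intramolecular hydrogen bond and is alkylated much more slowly.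

Step 5
Reactants: 6 2,4-bis(benzyloxy)-6-hydroxybenzaldehyde
Product: 7 2-(allyloxy)-4,6-bis(benzyloxy)benzaldehyde
Conditions: allyl bromide, K2CO3, DMF, 60 °C
Reagents that add atoms: allyl bromide, C=CCBr
Why: Williamson etherification under more forcing conditions caps the hydrogen-bonded phenol as an allyl ether, which cannot migrate to an alkoxide, survives aryllithium addition and is removable under neutral conditions in the presence of benzyl and silyl ethers.

Step 6
Reactants: 4 8-bromo-5,7,3',4'-tetra-O-benzyl-3-O-TBS-epicatechin; 7 2-(allyloxy)-4,6-bis(benzyloxy)benzaldehyde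
Product: 9 [2-(allyloxy)-4,6-bis(benzyloxy)phenyl](5,7,3',4'-tetra-O-benzyl-3-O-TBS-epicatechin-8-yl)methanol (both carbinol epimers), via aryllithium 8 (not isolated)
Conditions: t-BuLi (2.0 equiv), THF, −78 °C; then 7, −78 → −30 °C; H2O
Reagents that add atoms: none
Why: Bromine–lithium exchange at −78 °C gives the C8 aryllithium, whose 1,2-addition to the aldehyde fixes the lower unit regiospecifically at C8 and creates the carbinol carbon as an uncontrolled, inconsequential mixture because this carbon becomes trigonal in step 8.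

Step 7
Reactants: 9 [2-(allyloxy)-4,6-bis(benzyloxy)phenyl](5,7,3',4'-tetra-O-benzyl-3-O-TBS-epicatechin-8-yl)methanol
Product: 10 [4,6-bis(benzyloxy)-2-hydroxyphenyl](5,7,3',4'-tetra-O-benzyl-3-O-TBS-epicatechin-8-yl)methanol (both carbinol epimers)
Conditions: Pd(PPh3)4 (5 mol %), morpholine (5 equiv), THF, rt; crude product used directly
Reagents that add atoms: none
Why: Tsuji–Trost-type deallylation, in which zerovalent palladium ionises the aryl allyl ether to a π-allyl complex that morpholine captures, frees the phenol without acid so that the very ionisable diaryl carbinol, the benzyl ethers and the silyl ether should survive.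

Step 8
Reactants: 10 [4,6-bis(benzyloxy)-2-hydroxyphenyl](5,7,3',4'-tetra-O-benzyl-3-O-TBS-epicatechin-8-yl)methanol; 11 (tert-butyldimethylsilyloxy)acetaldehyde
Product: 14 3,4-trans-5,7-bis(benzyloxy)-3-(tert-butyldimethylsilyloxy)-4-(5,7,3',4'-tetra-O-benzyl-3-O-TBS-epicatechin-8-yl)chroman-2-ol (3R; anomeric mixture), via o-quinone methide 12 (not isolated), via enamine 13 (not isolated)
Conditions: (S)-α,α-diphenylprolinol trimethylsilyl ether (20 mol %), PhCO2H (20 mol %), 11 (3 equiv, slow addition), CH2Cl2, −20 °C → rt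
Reagents that add atoms: none
Why: Benzoic acid ionises the doubly oxygen-activated carbinol 10 with loss of water to the aryl-substituted o-quinone methide 12 while the amine condenses with 11 to the E-enamine 13; the enamine β-carbon adds to the exocyclic methide carbon (C3–C4), ring A rearomatises to the phenol, its oxygen adds to the iminium carbon (O1–C2), and the released water hydrolyses the N,O-acetal to lactol 14 and free catalyst. The closest known reaction type is the diarylprolinol silyl ether catalysed formal [4+2] (Michael addition then hemiacetalisation) of aldehydes with in situ generated aryl o-quinone methides, which gives 3,4-trans chroman-2-ols, and α-alkoxyacetaldehydes are established enamine donors for this catalyst class. The pyran ring closes by 6-exo-trig attack of the phenol oxygen on the iminium (or liberated aldehyde) carbon. C3 is set by the catalyst, whose diphenyl(silyloxy)methyl group blocks one face of the s-trans E-enamine so that the (S)-catalyst should deliver 3R; C4 is set relative to C3 by the anti Michael transition state that keeps the bulky epicatechinyl group away from the silyloxy group (3,4-trans); the anomeric C2 is uncontrolled and is erased in step 9. The step needs catalyst control to outweigh any bias from the lower-unit stereocentres, the nearest of which is four bonds from the methide carbon, and it needs a single quinone methide, which is secured because only one phenol is free and the methide carbon is the only electrophilic site; since the lower unit is already bonded through C8, no 4→6 isomer can form.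

Step 9
Reactants: 14 3,4-trans-5,7-bis(benzyloxy)-3-(tert-butyldimethylsilyloxy)-4-(5,7,3',4'-tetra-O-benzyl-3-O-TBS-epicatechin-8-yl)chroman-2-ol; 15 4-bromo-1,2-bis(benzyloxy)benzene
Product: 17 (1S,2R)-1-[3,4-bis(benzyloxy)phenyl]-3-[2,4-bis(benzyloxy)-6-hydroxyphenyl]-2-(tert-butyldimethylsilyloxy)-3-(5,7,3',4'-tetra-O-benzyl-3-O-TBS-epicatechin-8-yl)propan-1-ol (1,2-anti; C3 as C4 of 14), via Grignard reagent 16 (not isolated)
Conditions: 15, Mg, THF, rt (gives 16, 3 equiv); then 14, THF, −78 → 0 °C; H2O/NH4Cl work-up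
Reagents that add atoms: none
Why: The bromomagnesium salt of the lactol opens to the phenoxide and the α-silyloxy aldehyde, and Grignard addition under polar Felkin–Anh control (non-chelating OTBS anti to the incoming aryl) should set the new carbinol centre 1,2-anti, while the low temperature protects the α-centre from enolisation.

Step 10
Reactants: 17 (1S,2R)-1-[3,4-bis(benzyloxy)phenyl]-3-[2,4-bis(benzyloxy)-6-hydroxyphenyl]-2-(tert-butyldimethylsilyloxy)-3-(5,7,3',4'-tetra-O-benzyl-3-O-TBS-epicatechin-8-yl)propan-1-ol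
Product: 18 5,7,3',4'-tetra-O-benzyl-3-O-TBS-epicatechin-(4β→8)-5,7,3',4'-tetra-O-benzyl-3-O-TBS-epicatechin (upper ring C 2,3-cis-3,4-trans)
Conditions: PPh3, DIAD, toluene, 0 °C → rt
Reagents that add atoms: none
Why: Intramolecular Mitsunobu etherification, a 6-exo-tet SN2 displacement of the activated benzylic oxygen by the phenol with inversion, should convert the 1,2-anti carbinol into the 2,3-cis chroman with the 2-aryl group trans to the C4 aryl group (2R,3R middle unit).

Step 11
Reactants: 18 5,7,3',4'-tetra-O-benzyl-3-O-TBS-epicatechin-(4β→8)-5,7,3',4'-tetra-O-benzyl-3-O-TBS-epicatechin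
Product: 19 5,7,3',4'-tetra-O-benzylepicatechin-(4β→8)-5,7,3',4'-tetra-O-benzylepicatechin (octa-O-benzyl procyanidin B2; both 3-OH free)
Conditions: TBAF (6 equiv), THF, rt → 45 °C
Reagents that add atoms: none
Why: Fluoride-induced cleavage of both Si–O bonds, driven by the strong Si–F bond, exposes the two secondary 3-hydroxyls without touching benzyl ethers, the interflavan bond or any stereocentre.

Step 12
Reactants: 19 octa-O-benzyl procyanidin B2; 20 3,4,5-tris(benzyloxy)benzoic acid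
Product: 21 octa-O-benzyl procyanidin B2 3,3''-bis-O-[3,4,5-tris(benzyloxy)benzoate]
Conditions: 20 (3 equiv), DCC, DMAP, CH2Cl2, rt
Reagents that add atoms: none
Why: Steglich esterification, in which the DMAP-derived acylpyridinium acylates both hindered axial 3-hydroxyls with retention because no C–O bond at a stereocentre is broken.

Step 13
Reactants: 2 5,7,3',4'-tetra-O-benzylepicatechin
Product: 22 4β-(2-ethoxyethoxy)-5,7,3',4'-tetra-O-benzylepicatechin (4-alkoxy trans to the free 3-OH)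
Conditions: DDQ (2 equiv), 2-ethoxyethanol, CH2Cl2, rt
Reagents that add atoms: 2-ethoxyethanol, CCOCCO
Why: DDQ abstracts hydride from the benzylic C4, the resulting ring A-stabilised cation is trapped by 2-ethoxyethanol on the face opposite the 3-hydroxyl (4β), and this oxidative benzylic etherification stops at the mono-ether.

Step 14
Reactants: 21 octa-O-benzyl procyanidin B2 3,3''-bis-O-[3,4,5-tris(benzyloxy)benzoate]; 22 4β-(2-ethoxyethoxy)-5,7,3',4'-tetra-O-benzylepicatechin
Product: 23 5,7,3',4'-tetra-O-benzylepicatechin-(4β→8)-[5,7,3',4'-tetra-O-benzyl-3-O-(3,4,5-tris(benzyloxy)benzoyl)epicatechin]-(4β→8)-[5,7,3',4'-tetra-O-benzyl-3-O-(3,4,5-tris(benzyloxy)benzoyl)epicatechin]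
Conditions: 21 (1.5 equiv, excess recovered), 22 (1.0 equiv, slow addition), TMSOTf (0.3 equiv), CH2Cl2, −78 → −40 °C; Et3N quench
Reagents that add atoms: none
Why: Lewis-acid ionisation of the 4-alkoxy group gives the flavan-4-yl cation, and Friedel–Crafts alkylation by C8 of the middle unit of 21, the most nucleophilic free ring A position, on the face opposite the 3-hydroxyl of the cation should create the top C4 centre as 4β (3,4-trans), with the nucleophile in excess to suppress chain growth.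

Step 15
Reactants: 23 protected trimer
Product: 24 epicatechin-(4β→8)-epicatechin 3-O-gallate-(4β→8)-epicatechin 3-O-gallate (CNP0279403.1)
Conditions: H2 (1 atm), Pd(OH)2/C, THF/MeOH/H2O, rt
Reagents that add atoms: none
Why: Catalytic hydrogenolysis cleaves all eighteen benzyl ethers under neutral conditions that leave the gallate esters, the benzylic ring C–O bonds and the interflavan C–C bonds intact.

Compound list

1 | (−)-epicatechin | O[C@@H]1Cc2c(O)cc(O)cc2O[C@@H]1c1ccc(O)c(O)c1 | starting material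
2 | 5,7,3',4'-tetra-O-benzylepicatechin | O[C@@H]1Cc2c(OCc3ccccc3)cc(OCc3ccccc3)cc2O[C@@H]1c1ccc(OCc2ccccc2)c(OCc2ccccc2)c1 | intermediate
3 | 5,7,3',4'-tetra-O-benzyl-3-O-TBS-epicatechin | CC(C)(C)[Si](C)(C)O[C@@H]1Cc2c(OCc3ccccc3)cc(OCc3ccccc3)cc2O[C@@H]1c1ccc(OCc2ccccc2)c(OCc2ccccc2)c1 | intermediate
4 | 8-bromo-5,7,3',4'-tetra-O-benzyl-3-O-TBS-epicatechin | CC(C)(C)[Si](C)(C)O[C@@H]1Cc2c(OCc3ccccc3)cc(OCc3ccccc3)c(Br)c2O[C@@H]1c1ccc(OCc2ccccc2)c(OCc2ccccc2)c1 | intermediate
5 | 2,4,6-trihydroxybenzaldehyde | O=Cc1c(O)cc(O)cc1O | starting material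
6 | 2,4-bis(benzyloxy)-6-hydroxybenzaldehyde | O=Cc1c(O)cc(OCc2ccccc2)cc1OCc1ccccc1 | intermediate
7 | 2-(allyloxy)-4,6-bis(benzyloxy)benzaldehyde | C=CCOc1cc(OCc2ccccc2)cc(OCc2ccccc2)c1C=O | intermediate
8 | 8-lithio-5,7,3',4'-tetra-O-benzyl-3-O-TBS-epicatechin | CC(C)(C)[Si](C)(C)O[C@@H]1Cc2c(OCc3ccccc3)cc(OCc3ccccc3)c([Li])c2O[C@@H]1c1ccc(OCc2ccccc2)c(OCc2ccccc2)c1 | intermediate (not isolated)
9 | [2-(allyloxy)-4,6-bis(benzyloxy)phenyl](5,7,3',4'-tetra-O-benzyl-3-O-TBS-epicatechin-8-yl)methanol, carbinol epimers | CC(C)(C)[Si](C)(C)O[C@@H]1Cc2c(OCc3ccccc3)cc(OCc3ccccc3)c(C(O)c3c(OCC=C)cc(OCc4ccccc4)cc3OCc3ccccc3)c2O[C@@H]1c1ccc(OCc2ccccc2)c(OCc2ccccc2)c1 | intermediate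
10 | [4,6-bis(benzyloxy)-2-hydroxyphenyl](5,7,3',4'-tetra-O-benzyl-3-O-TBS-epicatechin-8-yl)methanol, carbinol epimers | CC(C)(C)[Si](C)(C)O[C@@H]1Cc2c(OCc3ccccc3)cc(OCc3ccccc3)c(C(O)c3c(O)cc(OCc4ccccc4)cc3OCc3ccccc3)c2O[C@@H]1c1ccc(OCc2ccccc2)c(OCc2ccccc2)c1 | intermediate
11 | (tert-butyldimethylsilyloxy)acetaldehyde | O=CCO[Si](C)(C)C(C)(C)C | starting material
12 | 3,5-bis(benzyloxy)-6-[(5,7,3',4'-tetra-O-benzyl-3-O-TBS-epicatechin-8-yl)methylidene]cyclohexa-2,4-dien-1-one (o-quinone methide, exocyclic alkene geometry not fixed) | CC(C)(C)[Si](C)(C)O[C@@H]1Cc2c(OCc3ccccc3)cc(OCc3ccccc3)c(C=C3C(=O)C=C(OCc4ccccc4)C=C3OCc3ccccc3)c2O[C@@H]1c1ccc(OCc2ccccc2)c(OCc2ccccc2)c1 | intermediate (not isolated)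
13 | (S)-1-[(E)-2-(tert-butyldimethylsilyloxy)ethenyl]-2-[diphenyl(trimethylsilyloxy)methyl]pyrrolidine (enamine of 11 and the catalyst) | CC(C)(C)[Si](C)(C)O/C=C/N1CCC[C@H]1C(c1ccccc1)(c1ccccc1)O[Si](C)(C)C | intermediate (not isolated)
14 | 3,4-trans-5,7-bis(benzyloxy)-3-(tert-butyldimethylsilyloxy)-4-(5,7,3',4'-tetra-O-benzyl-3-O-TBS-epicatechin-8-yl)chroman-2-ol, 3R, anomeric mixture | CC(C)(C)[Si](C)(C)O[C@@H]1[C@@H](c2c(OCc3ccccc3)cc(OCc3ccccc3)c3c2O[C@H](c2ccc(OCc4ccccc4)c(OCc4ccccc4)c2)[C@H](O[Si](C)(C)C(C)(C)C)C3)c2c(OCc3ccccc3)cc(OCc3ccccc3)cc2OC1O | intermediate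
15 | 4-bromo-1,2-bis(benzyloxy)benzene | Brc1ccc(OCc2ccccc2)c(OCc2ccccc2)c1 | starting material
16 | 3,4-bis(benzyloxy)phenylmagnesium bromide | Br[Mg]c1ccc(OCc2ccccc2)c(OCc2ccccc2)c1 | intermediate (not isolated)
17 | (1S,2R)-1-[3,4-bis(benzyloxy)phenyl]-3-[2,4-bis(benzyloxy)-6-hydroxyphenyl]-2-(tert-butyldimethylsilyloxy)-3-(5,7,3',4'-tetra-O-benzyl-3-O-TBS-epicatechin-8-yl)propan-1-ol, 1,2-anti | CC(C)(C)[Si](C)(C)O[C@@H]([C@@H](O)c1ccc(OCc2ccccc2)c(OCc2ccccc2)c1)[C@@H](c2c(OCc3ccccc3)cc(OCc3ccccc3)c3c2O[C@H](c2ccc(OCc4ccccc4)c(OCc4ccccc4)c2)[C@H](O[Si](C)(C)C(C)(C)C)C3)c2c(OCc3ccccc3)cc(OCc3ccccc3)cc2O | intermediate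
18 | 5,7,3',4'-tetra-O-benzyl-3-O-TBS-epicatechin-(4β→8)-5,7,3',4'-tetra-O-benzyl-3-O-TBS-epicatechin | CC(C)(C)[Si](C)(C)O[C@@H]1[C@@H](c2c(OCc3ccccc3)cc(OCc3ccccc3)c3c2O[C@H](c2ccc(OCc4ccccc4)c(OCc4ccccc4)c2)[C@H](O[Si](C)(C)C(C)(C)C)C3)c2c(OCc3ccccc3)cc(OCc3ccccc3)cc2O[C@@H]1c1ccc(OCc2ccccc2)c(OCc2ccccc2)c1 | intermediate
19 | octa-O-benzyl procyanidin B2 (both 3-OH free) | O[C@@H]1[C@@H](c2c(OCc3ccccc3)cc(OCc3ccccc3)c3c2O[C@H](c2ccc(OCc4ccccc4)c(OCc4ccccc4)c2)[C@H](O)C3)c2c(OCc3ccccc3)cc(OCc3ccccc3)cc2O[C@@H]1c1ccc(OCc2ccccc2)c(OCc2ccccc2)c1 | intermediate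
20 | 3,4,5-tris(benzyloxy)benzoic acid | OC(=O)c1cc(OCc2ccccc2)c(OCc2ccccc2)c(OCc2ccccc2)c1 | starting material
21 | octa-O-benzyl procyanidin B2 3,3''-bis-O-[3,4,5-tris(benzyloxy)benzoate] | O=C(O[C@@H]1[C@@H](c2c(OCc3ccccc3)cc(OCc3ccccc3)c3c2O[C@H](c2ccc(OCc4ccccc4)c(OCc4ccccc4)c2)[C@H](OC(=O)c2cc(OCc4ccccc4)c(OCc4ccccc4)c(OCc4ccccc4)c2)C3)c2c(OCc3ccccc3)cc(OCc3ccccc3)cc2O[C@@H]1c1ccc(OCc2ccccc2)c(OCc2ccccc2)c1)c1cc(OCc2ccccc2)c(OCc2ccccc2)c(OCc2ccccc2)c1 | intermediate
22 | 4β-(2-ethoxyethoxy)-5,7,3',4'-tetra-O-benzylepicatechin | CCOCCO[C@H]1c2c(OCc3ccccc3)cc(OCc3ccccc3)cc2O[C@H](c2ccc(OCc3ccccc3)c(OCc3ccccc3)c2)[C@@H]1O | intermediate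
23 | protected trimer: tetra-O-benzylepicatechin-(4β→8)-[tetra-O-benzyl-3-O-(tri-O-benzylgalloyl)epicatechin]-(4β→8)-[tetra-O-benzyl-3-O-(tri-O-benzylgalloyl)epicatechin] | O=C(O[C@@H]1[C@@H](c2c(OCc3ccccc3)cc(OCc3ccccc3)c3c2O[C@H](c2ccc(OCc4ccccc4)c(OCc4ccccc4)c2)[C@H](OC(=O)c2cc(OCc4ccccc4)c(OCc4ccccc4)c(OCc4ccccc4)c2)C3)c2c(OCc3ccccc3)cc(OCc3ccccc3)c([C@H]3c4c(OCc5ccccc5)cc(OCc5ccccc5)cc4O[C@H](c4ccc(OCc5ccccc5)c(OCc5ccccc5)c4)[C@@H]3O)c2O[C@@H]1c1ccc(OCc2ccccc2)c(OCc2ccccc2)c1)c1cc(OCc2ccccc2)c(OCc2ccccc2)c(OCc2ccccc2)c1 | intermediate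
24 | epicatechin-(4β→8)-epicatechin 3-O-gallate-(4β→8)-epicatechin 3-O-gallate (CNP0279403.1) | O=C(O[C@@H]1[C@@H](c2c(O)cc(O)c3c2O[C@H](c2ccc(O)c(O)c2)[C@H](OC(=O)c2cc(O)c(O)c(O)c2)C3)c2c(O)cc(O)c([C@H]3c4c(O)cc(O)cc4O[C@H](c4ccc(O)c(O)c4)[C@@H]3O)c2O[C@@H]1c1ccc(O)c(O)c1)c1cc(O)c(O)c(O)c1 | target

Total step count: 15. Longest linear sequence: 12 steps (steps 1–3, 6–12, 14 and 15, from 1 to 24).

Steps most likely to fail

Step 8. The resident lower-unit stereocentres may oppose the catalyst, eroding facial and anti selectivity, or the strongly stabilised quinone methide may react too slowly so that aldehyde self-aldolisation takes over. The fallback abandons the annulation and makes the same interflavan bond by cation chemistry: it sets out from 3 and 22. TMSOTf-catalysed Friedel–Crafts coupling of the flavan-4-yl cation from 22 with an excess of 3 (attack through C8, trans to the 3-OH) should give 5,7,3',4'-tetra-O-benzylepicatechin-(4β→8)-5,7,3',4'-tetra-O-benzyl-3-O-TBS-epicatechin F1, and TBAF desilylation comes back to the route at 19.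

Step 10. The electron-rich benzylic oxyphosphonium may ionise before displacement, so that inversion is lost and the 2,3-trans ring forms; insufficient Felkin selectivity in step 9 would have the same consequence.

Step 14. The cation from 22 may alkylate a second molecule of 22 or the product trimer at the free C8 of its top unit, giving oligomers instead of the trimer. The fallback blocks that position and sets out from 2. NBS should give 8-bromo-5,7,3',4'-tetra-O-benzylepicatechin F2, and DDQ with 2-ethoxyethanol should give 8-bromo-4β-(2-ethoxyethoxy)-5,7,3',4'-tetra-O-benzylepicatechin F3. TMSOTf coupling of F3 with 21 should give the 8-bromo protected trimer F4, which can no longer act as a nucleophile at its top unit. Hydrogenolysis (H2, Pd(OH)2/C, Et3N, THF/MeOH/H2O) should remove the benzyl groups and the bromine together and come back to the route at 24.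

Further compounds

F1 | step 8 | 5,7,3',4'-tetra-O-benzylepicatechin-(4β→8)-5,7,3',4'-tetra-O-benzyl-3-O-TBS-epicatechin | O[C@@H]1[C@@H](c2c(OCc3ccccc3)cc(OCc3ccccc3)c3c2O[C@H](c2ccc(OCc4ccccc4)c(OCc4ccccc4)c2)[C@H](O[Si](C)(C)C(C)(C)C)C3)c2c(OCc3ccccc3)cc(OCc3ccccc3)cc2O[C@@H]1c1ccc(OCc2ccccc2)c(OCc2ccccc2)c1
F2 | step 14 | 8-bromo-5,7,3',4'-tetra-O-benzylepicatechin | O[C@@H]1Cc2c(OCc3ccccc3)cc(OCc3ccccc3)c(Br)c2O[C@@H]1c1ccc(OCc2ccccc2)c(OCc2ccccc2)c1
F3 | step 14 | 8-bromo-4β-(2-ethoxyethoxy)-5,7,3',4'-tetra-O-benzylepicatechin | CCOCCO[C@H]1c2c(OCc3ccccc3)cc(OCc3ccccc3)c(Br)c2O[C@H](c2ccc(OCc3ccccc3)c(OCc3ccccc3)c2)[C@@H]1O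
F4 | step 14 | protected trimer 23 carrying bromine at C8 of the top unit | O=C(O[C@@H]1[C@@H](c2c(OCc3ccccc3)cc(OCc3ccccc3)c3c2O[C@H](c2ccc(OCc4ccccc4)c(OCc4ccccc4)c2)[C@H](OC(=O)c2cc(OCc4ccccc4)c(OCc4ccccc4)c(OCc4ccccc4)c2)C3)c2c(OCc3ccccc3)cc(OCc3ccccc3)c([C@H]3c4c(OCc5ccccc5)cc(OCc5ccccc5)c(Br)c4O[C@H](c4ccc(OCc5ccccc5)c(OCc5ccccc5)c4)[C@@H]3O)c2O[C@@H]1c1ccc(OCc2ccccc2)c(OCc2ccccc2)c1)c1cc(OCc2ccccc2)c(OCc2ccccc2)c(OCc2ccccc2)c1
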